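**Plan**

1. Retrosynthetic cuts, in order: the C13–O angelate ester and the C11–O aryl ether; then C8–O and C9–C11 (back to a C9 ketone with a 7-ene); then ring A across C3–C4; last C10–C1 and C10–CH3, which leads to (S)-carvone.
2. Enabling feature: in ring A the quaternary C4 carries a CH2–O arm (C13) and is bonded to the carbinol carbon C3. C4 can therefore be the tertiary radical released by opening a strained 2-methyloxirane (its oxygen ends on C13), and C3 the carbon of an aldehyde.
3. Forward order: (S)-carvone is ring B (C5–C10, with C12 and the isopropenyl group that becomes C4, C13 and C14). Two α'-alkylations build quaternary C10, and ring A closes by Cp2TiCl-mediated epoxide opening and 6-exo radical addition to the C3 aldehyde.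
4. Ring B is finished on the trans-decalin: C9 methylenation, hydroboration (C11–OH), Mukaiyama hydration (8-OH), Mitsunobu etherification with umbelliferone, acetal hydrolysis, and angeloylation of the primary C13–OH.
5. Stereochemistry: C5 comes from carvone; C10 from alkylation anti to the isopropenyl group; C4 and C3 from the chair transition state of the ring closure; C9 and C8 from reagent approach anti to the axial C10 methyl.

Key step: step 6

Remark: the decalin compounds are numbered as drimanes (ring A = C1–C5 and C10, ring B = C5–C10, C11 on C9, C12 = methyl on C8, C13 = oxygenated carbon on C4, C14 = methyl on C4, C15 = methyl on C10), and the ester in the SMILES is read as the (Z)-2-methylbut-2-enoate (angelate).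

**Route**

Step 1
Reactants: 1 (S)-(+)-carvone
Product: 3 (5S,6R)-2,6-dimethyl-5-(prop-1-en-2-yl)cyclohex-2-en-1-one, via lithium dienolate 2 (not isolated)
Conditions: LiN(iPr)2, THF, −78 °C; MeI, −78 → 0 °C
Reagents that add atoms: iodomethane (CI); lithium diisopropylamide (CC(C)[N-]C(C)C.[Li+]; lithium in 2 only)
Why: Kinetic α'-deprotonation gives the cross-conjugated dienolate 2, and its C-alkylation (enolate alkylation) installs the future C15 methyl; the new centre (expected mainly trans, carried on as the epimer mixture) is planarized again in step 2, so its configuration does not matter.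

Step 2
Reactants: 3 (5S,6R)-2,6-dimethyl-5-(prop-1-en-2-yl)cyclohex-2-en-1-one
Product: 5 (5R,6R)-2,6-dimethyl-6-(prop-2-en-1-yl)-5-(prop-1-en-2-yl)cyclohex-2-en-1-one, via lithium dienolate 4 (not isolated)
Conditions: LiN(iPr)2, THF, −78 °C; allyl bromide, DMPU, −78 → −20 °C
Reagents that add atoms: allyl bromide (C=CCBr); lithium diisopropylamide (CC(C)[N-]C(C)C.[Li+]; lithium in 4 only)
Why: Enolate alkylation of the tetrasubstituted dienolate 4 should occur on the face opposite the neighbouring isopropenyl group, which sets the quaternary centre (future C10) with the three-carbon arm trans and the methyl cis to isopropenyl, as the trans ring fusion requires.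

Step 3
Reactants: 5 (5R,6R)-2,6-dimethyl-6-(prop-2-en-1-yl)-5-(prop-1-en-2-yl)cyclohex-2-en-1-one
Product: 7 (5R,6R)-6-(3-hydroxypropyl)-2,6-dimethyl-5-(prop-1-en-2-yl)cyclohex-2-en-1-one, via catechol boronate 6 (not isolated)
Conditions: catecholborane, RhCl(PPh3)3 (2 mol %), THF, 0 °C → rt; then H2O2, pH 7 phosphate buffer, EtOH, 0 °C
Reagents that add atoms: hydrogen peroxide (OO); catecholborane (B1Oc2ccccc2O1; in 6 only)
Why: Rhodium-catalysed anti-Markovnikov hydroboration is far faster at the monosubstituted allyl double bond than at the 1,1-disubstituted isopropenyl group or the ketone, and buffered peroxide oxidation of 6 with retention gives the primary alcohol without Weitz–Scheffer epoxidation of the enone.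

Step 4
Reactants: 7 (5R,6R)-6-(3-hydroxypropyl)-2,6-dimethyl-5-(prop-1-en-2-yl)cyclohex-2-en-1-one
Product: 8 (5S,6R)-6-(3-hydroxypropyl)-2,6-dimethyl-5-(2-methyloxiran-2-yl)cyclohex-2-en-1-one (both epimers at the oxirane carbon)
Conditions: mCPBA, CH2Cl2, 0 °C
Reagents that add atoms: 3-chloroperbenzoic acid (OOC(=O)c1cccc(Cl)c1)
Why: Prilezhaev epoxidation takes the electron-rich 1,1-disubstituted double bond and not the electron-poor enone; the oxirane carbon forms as both epimers, which is harmless because it becomes a planar radical in step 6.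

Step 5
Reactants: 8 (5S,6R)-6-(3-hydroxypropyl)-2,6-dimethyl-5-(2-methyloxiran-2-yl)cyclohex-2-en-1-one
Product: 9 3-[(1R,6S)-1,3-dimethyl-6-(2-methyloxiran-2-yl)-2-oxocyclohex-3-en-1-yl]propanal
Conditions: Dess–Martin periodinane, pyridine, CH2Cl2, 0 °C → rt
Reagents that add atoms: none
Why: Dess–Martin oxidation converts the primary alcohol into the aldehyde under buffered conditions that spare the oxirane and do not over-oxidize.

Step 6
Reactants: 9 3-[(1R,6S)-1,3-dimethyl-6-(2-methyloxiran-2-yl)-2-oxocyclohex-3-en-1-yl]propanal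
Product: 10 (3R,4S,5R,10R)-3,13-dihydroxy-11-nordrim-7-en-9-one
Conditions: Cp2TiCl2 (2.5 equiv), Zn dust, THF, rt (gives Cp2TiCl); 9 added slowly at high dilution; then 1 M HCl
Reagents that add atoms: none
Why: Cp2TiCl (trivalent titanium) transfers one electron to the oxirane of 9, the C–O bond at the more substituted carbon breaks and leaves the tertiary β-titanoxy radical at C4 (both oxirane epimers give the same planar radical), which adds to the aldehyde carbon C3; a second Cp2TiCl reduces the resulting alkoxyl radical to the titanium alkoxide, which makes the addition irreversible, and protonation on work-up gives diol 10. The closest known reaction type is the titanocene chloride-mediated cyclization of epoxy aldehydes, epoxy ketones and epoxy nitriles (Nugent–RajanBabu epoxide opening followed by radical addition to C=O or C≡N). Ring A closes in the 6-exo-trig mode onto the carbonyl carbon through a chair transition state fused trans to ring B, because the tether on C10 and the radical carbon on C5 are both equatorial on the cyclohexenone. At C4 the titanoxymethyl arm, far larger than methyl, should take the equatorial site to avoid the 1,3-diaxial contact with the axial C10 methyl, which leaves the C4 methyl axial as in the target; at C3 the carbonyl oxygen should lie pseudo-equatorial, gauche to the equatorial CH2O–Ti arm so that titanium can bridge both oxygens, which gives the equatorial 3-hydroxyl. The step needs chemoselectivity for the epoxide over the enone and the aliphatic aldehyde, which Cp2TiCl should provide at room temperature (closure onto the enone would need a four-membered ring), and it needs cyclization to outrun reduction of the radical, which is favoured by the slow capture of hindered tertiary radicals by Cp2TiCl and by slow addition of 9.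

Step 7
Reactants: 10 (3R,4S,5R,10R)-3,13-dihydroxy-11-nordrim-7-en-9-one
Product: 11 (3R,4S,5R,10R)-3,13-(isopropylidenedioxy)-11-nordrim-7-en-9-one
Conditions: 2,2-dimethoxypropane, PPTS (cat.), acetone, rt
Reagents that add atoms: 2,2-dimethoxypropane (COC(C)(C)OC)
Why: Acid-catalysed transacetalization ties the diequatorial 1,3-diol (3-OH and C13-OH) into a chair 1,3-dioxane, which masks both hydroxyls through the basic, hydridic and radical steps that follow.

Step 8
Reactants: 11 (3R,4S,5R,10R)-3,13-(isopropylidenedioxy)-11-nordrim-7-en-9-one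
Product: 12 (3R,4S,5S,10R)-3,13-(isopropylidenedioxy)drima-7,9(11)-diene
Conditions: Ph3PCH3Br, KOtBu, toluene, 90 °C
Reagents that add atoms: methyltriphenylphosphonium bromide (C[P+](c1ccccc1)(c1ccccc1)c1ccccc1.[Br-])
Why: Wittig methylenation with the small non-stabilized ylide converts the hindered C9 ketone, which has no α-hydrogen, into the exocyclic C9=C11 alkene.

Step 9
Reactants: 12 (3R,4S,5S,10R)-3,13-(isopropylidenedioxy)drima-7,9(11)-diene
Product: 14 (3R,4S,5S,9R,10R)-3,13-(isopropylidenedioxy)drim-7-en-11-ol, via B-alkyl-9-BBN adduct 13 (not isolated)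
Conditions: 9-BBN, THF, 0 °C → rt; then NaOH, H2O2, 0 °C → rt
Reagents that add atoms: hydrogen peroxide (OO); 9-borabicyclo[3.3.1]nonane (B1C2CCCC1CCC2; in 13 only)
Why: Hydroboration–oxidation with the bulky borane places boron on the terminal C11 and leaves the trisubstituted 7,8-alkene, and the syn addition should deliver hydrogen to C9 from the face opposite the axial C10 methyl, which sets C9 with the CH2OH arm equatorial.

Step 10
Reactants: 14 (3R,4S,5S,9R,10R)-3,13-(isopropylidenedioxy)drim-7-en-11-ol
Product: 16 (3R,4S,5S,8S,9R,10R)-3,13-(isopropylidenedioxy)drimane-8,11-diol, via tertiary hydroperoxide 15 (not isolated)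
Conditions: Co(acac)2 (20 mol %), PhSiH3, O2 (1 atm), iPrOH, rt; then PPh3
Reagents that add atoms: dioxygen (O=O)
Why: Mukaiyama hydration (cobalt-hydride hydrogen-atom transfer to C7, capture of the tertiary C8 radical by O2, reduction of the hydroperoxide by PPh3) gives the Markovnikov tertiary alcohol, and the C–O bond should form equatorially on the face away from the syn-axial C10 methyl, which sets C8.

Step 11
Reactants: 16 (3R,4S,5S,8S,9R,10R)-3,13-(isopropylidenedioxy)drimane-8,11-diol; 17 umbelliferone (7-hydroxycoumarin)
Product: 18 7-{[(3R,4S,5S,8S,9R,10R)-8-hydroxy-3,13-(isopropylidenedioxy)driman-11-yl]oxy}-2H-chromen-2-one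
Conditions: PPh3, DIAD, THF, 0 → 40 °C
Reagents that add atoms: none
Why: Mitsunobu etherification activates only the primary C11 hydroxyl (the tertiary 8-OH gives no reactive oxyphosphonium ion), and the acidic phenol of 17 displaces it in an SN2 step at a carbon that is not a stereocentre.

Step 12
Reactants: 18 7-{[(3R,4S,5S,8S,9R,10R)-8-hydroxy-3,13-(isopropylidenedioxy)driman-11-yl]oxy}-2H-chromen-2-one
Product: 19 7-{[(3R,4S,5S,8S,9R,10R)-3,8,13-trihydroxydriman-11-yl]oxy}-2H-chromen-2-one
Conditions: AcOH/H2O (4:1), 40 °C
Reagents that add atoms: none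
Why: Mild aqueous acid hydrolyses the isopropylidene acetal without ionizing the tertiary 8-hydroxyl or touching the aryl ether and the coumarin lactone.

Step 13
Reactants: 19 7-{[(3R,4S,5S,8S,9R,10R)-3,8,13-trihydroxydriman-11-yl]oxy}-2H-chromen-2-one; 20 angelic acid ((Z)-2-methylbut-2-enoic acid)
Product: 22 (3R,4S,5S,8S,9R,10R)-3,8-dihydroxy-11-[(2-oxo-2H-chromen-7-yl)oxy]driman-13-yl (Z)-2-methylbut-2-enoate (CNP0139045.1), via mixed anhydride 21 (not isolated)
Conditions: 20, 2,4,6-trichlorobenzoyl chloride, Et3N, toluene, rt; then 19, toluene, 75 °C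
Reagents that add atoms: 2,4,6-trichlorobenzoyl chloride (O=C(Cl)c1c(Cl)cc(Cl)cc1Cl; in 21 only)
Why: Yamaguchi-type esterification through mixed anhydride 21, run without a nucleophilic amine catalyst, should acylate the primary C13 hydroxyl in preference to the hindered secondary 3-OH and the tertiary 8-OH, and it avoids the reversible conjugate addition that would isomerize the (Z)-angelate to the (E)-tiglate.

**Compound list**

1 | (S)-(+)-carvone | CC1=CC[C@@H](CC1=O)C(C)=C | starting material
2 | lithium dienolate of 1 (C6 deprotonated) | CC1=CC[C@H](C(C)=C)C=C1[O-].[Li+] | intermediate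
3 | (5S,6R)-2,6-dimethyl-5-(prop-1-en-2-yl)cyclohex-2-en-1-one (expected major epimer shown) | CC1=CC[C@H](C(C)=C)[C@@H](C)C1=O | intermediate
4 | lithium dienolate of 3 (C6 deprotonated) | CC1=CC[C@H](C(C)=C)C(C)=C1[O-].[Li+] | intermediate
5 | (5R,6R)-2,6-dimethyl-6-(prop-2-en-1-yl)-5-(prop-1-en-2-yl)cyclohex-2-en-1-one | CC1=CC[C@H](C(C)=C)[C@@](C)(CC=C)C1=O | intermediate
6 | catechol boronate of 5 (boron on the terminal carbon of the former allyl group) | CC1=CC[C@H](C(C)=C)[C@@](C)(CCCB2Oc3ccccc3O2)C1=O | intermediate
7 | (5R,6R)-6-(3-hydroxypropyl)-2,6-dimethyl-5-(prop-1-en-2-yl)cyclohex-2-en-1-one | CC1=CC[C@H](C(C)=C)[C@@](C)(CCCO)C1=O | intermediate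
8 | (5S,6R)-6-(3-hydroxypropyl)-2,6-dimethyl-5-(2-methyloxiran-2-yl)cyclohex-2-en-1-one (both oxirane epimers) | CC1=CC[C@H](C2(C)CO2)[C@@](C)(CCCO)C1=O | intermediate
9 | 3-[(1R,6S)-1,3-dimethyl-6-(2-methyloxiran-2-yl)-2-oxocyclohex-3-en-1-yl]propanal (both oxirane epimers) | CC1=CC[C@H](C2(C)CO2)[C@@](C)(CCC=O)C1=O | intermediate
10 | (3R,4S,5R,10R)-3,13-dihydroxy-11-nordrim-7-en-9-one (trans-decalin; 3-OH and C13 arm equatorial) | OC[C@]1(C)[C@H]2CC=C(C)C(=O)[C@]2(C)CC[C@H]1O | intermediate
11 | (3R,4S,5R,10R)-3,13-(isopropylidenedioxy)-11-nordrim-7-en-9-one | CC1(C)OC[C@]2(C)[C@H]3CC=C(C)C(=O)[C@]3(C)CC[C@H]2O1 | intermediate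
12 | (3R,4S,5S,10R)-3,13-(isopropylidenedioxy)drima-7,9(11)-diene | CC1(C)OC[C@]2(C)[C@H]3CC=C(C)C(=C)[C@]3(C)CC[C@H]2O1 | intermediate
13 | B-alkyl-9-BBN adduct of 12 (boron on C11, 9-H anti to the C10 methyl) | CC1(C)OC[C@]2(C)[C@H]3CC=C(C)[C@@H](CB4C5CCCC4CCC5)[C@]3(C)CC[C@H]2O1 | intermediate
14 | (3R,4S,5S,9R,10R)-3,13-(isopropylidenedioxy)drim-7-en-11-ol | CC1(C)OC[C@]2(C)[C@H]3CC=C(C)[C@@H](CO)[C@]3(C)CC[C@H]2O1 | intermediate
15 | (3R,4S,5S,8S,9R,10R)-8-hydroperoxy-3,13-(isopropylidenedioxy)driman-11-ol | CC1(C)OC[C@]2(C)[C@H]3CC[C@](C)(OO)[C@@H](CO)[C@]3(C)CC[C@H]2O1 | intermediate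
16 | (3R,4S,5S,8S,9R,10R)-3,13-(isopropylidenedioxy)drimane-8,11-diol | CC1(C)OC[C@]2(C)[C@H]3CC[C@](C)(O)[C@@H](CO)[C@]3(C)CC[C@H]2O1 | intermediate
17 | umbelliferone (7-hydroxy-2H-chromen-2-one) | O=c1ccc2ccc(O)cc2o1 | starting material
18 | 7-{[(3R,4S,5S,8S,9R,10R)-8-hydroxy-3,13-(isopropylidenedioxy)driman-11-yl]oxy}-2H-chromen-2-one | CC1(C)OC[C@]2(C)[C@H]3CC[C@](C)(O)[C@@H](COc4ccc5ccc(=O)oc5c4)[C@]3(C)CC[C@H]2O1 | intermediate
19 | 7-{[(3R,4S,5S,8S,9R,10R)-3,8,13-trihydroxydriman-11-yl]oxy}-2H-chromen-2-one | OC[C@]1(C)[C@H]2CC[C@](C)(O)[C@@H](COc3ccc4ccc(=O)oc4c3)[C@]2(C)CC[C@H]1O | intermediate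
20 | angelic acid ((Z)-2-methylbut-2-enoic acid) | C/C=C(/C)C(=O)O | starting material
21 | (Z)-2-methylbut-2-enoic 2,4,6-trichlorobenzoic anhydride | C/C=C(/C)C(=O)OC(=O)c1c(Cl)cc(Cl)cc1Cl | intermediate
22 | (3R,4S,5S,8S,9R,10R)-3,8-dihydroxy-11-[(2-oxo-2H-chromen-7-yl)oxy]driman-13-yl (Z)-2-methylbut-2-enoate (CNP0139045.1) | C/C=C(/C)C(=O)OC[C@]1(C)[C@H]2CC[C@](C)(O)[C@@H](COc3ccc4ccc(=O)oc4c3)[C@]2(C)CC[C@H]1O | target

**Step count**

Total steps: 13. Longest linear sequence: 13 steps, from (S)-carvone.

**Steps most likely to fail**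

Step 6. The addition of the C4 radical to the aldehyde may be unselective between the two carbonyl faces, because the alkoxyl radical can reopen before it is reduced; this would give a mixture of C3 epimers. The fallback sets out from compound 8 and moves C3 to the nitrile oxidation level, so that the closure is irreversible and C3 is set afterwards by hydride. One-pot oxidation of 8 (TEMPO cat., PhI(OAc)2, NH4OAc, MeCN/H2O) should give 3-[(1R,6S)-1,3-dimethyl-6-(2-methyloxiran-2-yl)-2-oxocyclohex-3-en-1-yl]propanenitrile F1. Treatment of F1 with Cp2TiCl2/Zn in THF (epoxide opening, 6-exo-dig radical addition to the nitrile, acidic work-up) should give (4S,5S,10R)-13-hydroxy-11-nordrim-7-ene-3,9-dione F2. NaBH4 in MeOH/CH2Cl2 at −78 °C should then reduce the saturated 3-ketone in preference to the hindered conjugated 9-ketone, with axial hydride delivery opposite the axial C4 methyl, to give the equatorial alcohol. The fallback comes back to the route at compound 10.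

Step 10. The planar C8 radical may be captured by oxygen on both faces, or be reduced to the alkane, so that the tertiary alcohol forms as a C8 epimer mixture. The fallback sets out from compound 14 and fixes the C8–O bond by a concerted, face-selective step. mCPBA in CH2Cl2 should epoxidize the 7,8-alkene on the face opposite the axial C10 methyl to give the 7,8-epoxide of 14 (oxirane oxygen anti to the C10 methyl) F3. LiEt3BH in THF should then open F3 by SN2 attack of hydride at the secondary C7, which leaves the C8–O bond untouched. The fallback comes back to the route at compound 16.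

Step 11. Displacement at the congested C11 oxyphosphonium ion (flanked by fully substituted C8 and C10) may be slow, so that alkylation of the hydrazide by-product or elimination takes over. The fallback sets out from compound 16 and forms the ether at the aryl carbon instead: palladium-catalysed C–O cross-coupling of the primary alcohol of 16 with commercial 7-bromocoumarin (Pd2(dba)3, RockPhos, Cs2CO3, toluene, 90 °C; Buchwald–Hartwig-type etherification), in which the tertiary 8-OH should not compete. No substitution at C11 is needed and no new compound is made on the way (F0). The fallback comes back to the route at compound 18.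

**Further compounds**

F1 | step 6 | 3-[(1R,6S)-1,3-dimethyl-6-(2-methyloxiran-2-yl)-2-oxocyclohex-3-en-1-yl]propanenitrile | CC1=CC[C@H](C2(C)CO2)[C@@](C)(CCC#N)C1=O
F2 | step 6 | (4S,5S,10R)-13-hydroxy-11-nordrim-7-ene-3,9-dione | OC[C@]1(C)[C@H]2CC=C(C)C(=O)[C@]2(C)CCC1=O
F3 | step 10 | 7,8-epoxide of 14 (oxirane oxygen anti to the C10 methyl) | CC1(C)OC[C@]2(C)[C@H]3C[C@@H]4O[C@]4(C)[C@@H](CO)[C@]3(C)CC[C@H]2O1
F0 | step 11 | none | none
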